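**Retrosynthetic overview**

1. The target comes from a prenyl-bearing triol by two angeloylations (ring O-2 and side-chain O), acetylation at O-3 and a final asymmetric epoxidation of the prenyl group. The side chain is joined at the bond between the C(=CH2) carbon and the carbinol carbon by a Ni/Cr coupling of a ring-bound alkenyl triflate with 4-methylpent-3-enal.
2. The alkenyl triflate comes from a methyl ketone and this from an epoxy Weinreb amide. The ring epoxide is closed by SN2 attack of the tertiary C1 hydroxyl on a C6 mesylate; that tertiary oxygen and the amide carbon are the two ends of a former lactone bridge.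
3. The bridged lactone is elaborated by OsO4 dihydroxylation on the face of the lactone bridge (sets C2 and C3) and a Baeyer–Villiger oxidation that turns an acetyl group into the C6 oxygen. The lactone itself is the [4+2] adduct of 6-methyl-2H-pyran-2-one and but-3-en-2-one, which forms the C4–C5 and C6–C1 bonds of the target ring.
4. Enabling feature: in the 7-oxabicyclo[4.1.0]heptane of the target (C1 = methyl-bearing epoxide carbon, C4 = carbon carrying the side chain), C1 and C4 are 1,4-related across the cyclohexane and carry, cis to each other, the epoxide oxygen O7 and the side-chain carbon C(=CH2). Joined as O–C(=O), these make the cyclohexane the carbocycle of a 2-oxabicyclo[2.2.2]oct-5-en-3-one, a pyranone cycloadduct. This bridge is absent from the target and relays one catalyst-set stereocentre to all five ring stereocentres.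
5. Ring order: cyclohexane ring with the temporary lactone bridge (step 1), bridge opened (step 5), ring epoxide (step 7), side-chain epoxide (step 15).

Key step: step 1

Remark: 6-methyl-2H-pyran-2-one, but-3-en-2-one, 4-methylpent-3-en-1-ol and angelic acid are taken as purchasable; bridged lactones are numbered as 2-oxabicyclo[2.2.2]octanes (C1 methyl-bearing bridgehead, O2, C3 carbonyl, C4 bridgehead, C7 next to C1), the epoxides as 7-oxabicyclo[4.1.0]heptanes as in the target.

**Route**

Step 1
Reactants: 1 6-methyl-2H-pyran-2-one; 2 but-3-en-2-one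
Product: 3 (1R,4R,7R)-7-acetyl-1-methyl-2-oxabicyclo[2.2.2]oct-5-en-3-one (acetyl endo: syn to C5=C6, anti to the O2–C3 bridge)
Conditions: (S)-3,3-diphenyl-1-(2-methylphenyl)tetrahydro-1H,3H-pyrrolo[1,2-c][1,3,2]oxazaborole·HNTf2 (20 mol%), 2 (3 equiv), CH2Cl2, −40 → −20 °C
Reagents that add atoms: none
Why: Proposed new method: the protonated oxazaborolidine binds the carbonyl oxygen of 2 and lowers its LUMO, and the s-cis-locked dienyl ester C3=C4–C5=C6 of 1 adds in a concerted, asynchronous normal-demand [4+2] cycloaddition in which the nucleophilic C3 bonds first to the CH2 terminus and C6, whose developing positive charge is carried by the ring oxygen and the methyl group, then bonds to the acetyl-bearing carbon. The closest known reaction types are the thermal Diels–Alder additions of 2-pyranones to acrylic dienophiles, which give the same bridged lactones, and the oxazaborolidinium-catalysed enantioselective Diels–Alder additions of enones and acrylates to weak dienes such as buta-1,3-diene and furan; the combination of the two is not established. One suprafacial/suprafacial [4+2] closure forms the carbocyclic six-membered ring and with it the 2-oxabicyclo[2.2.2]octene, in which the O–C(=O) unit of 1 has become the two-atom bridge. The bridgeheads C1 and C4 are tied to each other by that bridge, C7 is set by the endo rule (acetyl under C4–C5 of the diene, hence syn to the new C5=C6 and anti to the lactone bridge), and the absolute sense comes from the catalyst, whose enantiomer is chosen so that the diene adds to the Cα-Si face of bound 2 (the antipode is used if the working model for this diene proves reversed). The step needs regio-, endo- and face selectivity without loss of CO2: the first is secured by the polarisation of 1 (largest HOMO coefficient at C3) and sharpened by the Lewis acid, the second by the Lewis-acid-enhanced endo preference, and the low temperature keeps the adduct from cycloreversion and the β-acyloxy ketone from β-elimination. Because the carbonyl of 1 can compete for boron, 2 is used in excess.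

Step 2
Reactants: 3 (1R,4R,7R)-7-acetyl-1-methyl-2-oxabicyclo[2.2.2]oct-5-en-3-one
Product: 4 (1S,4R,5R,6R,7R)-7-acetyl-5,6-dihydroxy-1-methyl-2-oxabicyclo[2.2.2]octan-3-one (both hydroxyls syn to the O2–C3 bridge)
Conditions: OsO4 (2 mol%), NMO, acetone/H2O, 0 °C → rt
Reagents that add atoms: N-methylmorpholine N-oxide, C[N+]1([O-])CCOCC1; water, O
Why: Upjohn dihydroxylation, in which OsO4 should add suprafacially to the C5=C6 face that carries only the O–C(=O) bridge because the other face is screened by the CH2–CH(Ac) bridge with its endo acetyl group, so that C5 and C6 are both set cis to the lactone bridge; neutral work-up and immediate silylation forestall lactone migration to O-6.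

Step 3
Reactants: 4 (1S,4R,5R,6R,7R)-7-acetyl-5,6-dihydroxy-1-methyl-2-oxabicyclo[2.2.2]octan-3-one
Product: 5 (1S,4R,5R,6R,7R)-7-acetyl-1-methyl-5,6-bis(triethylsilyloxy)-2-oxabicyclo[2.2.2]octan-3-one
Conditions: TESOTf, 2,6-lutidine, CH2Cl2, −78 → 0 °C
Reagents that add atoms: triethylsilyl trifluoromethanesulfonate, CC[Si](CC)(CC)OS(=O)(=O)C(F)(F)F
Why: Silyl ether formation with the silyl triflate and a hindered weak base should protect both crowded secondary hydroxyls at low temperature without enolising the methyl ketone; no stereocentre is touched.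

Step 4
Reactants: 5 (1S,4R,5R,6R,7R)-7-acetyl-1-methyl-5,6-bis(triethylsilyloxy)-2-oxabicyclo[2.2.2]octan-3-one
Product: 6 (1S,4R,5R,6R,7R)-1-methyl-3-oxo-5,6-bis(triethylsilyloxy)-2-oxabicyclo[2.2.2]octan-7-yl acetate
Conditions: mCPBA, NaHCO3, CH2Cl2, rt
Reagents that add atoms: 3-chloroperoxybenzoic acid, OOC(=O)c1cccc(Cl)c1
Why: Baeyer–Villiger oxidation, in which the secondary ring carbon C7 migrates in preference to methyl and with retention, so the endo acetyl group becomes an endo acetate anti to the lactone oxygen on C1.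

Step 5
Reactants: 6 (1S,4R,5R,6R,7R)-1-methyl-3-oxo-5,6-bis(triethylsilyloxy)-2-oxabicyclo[2.2.2]octan-7-yl acetate
Product: 7 (1R,2R,3R,4S,5R)-4,5-dihydroxy-N-methoxy-N,4-dimethyl-2,3-bis(triethylsilyloxy)cyclohexane-1-carboxamide
Conditions: MeNH(OMe)·HCl, AlMe3 (5 equiv each), CH2Cl2, 0 °C → rt
Reagents that add atoms: N,O-dimethylhydroxylamine hydrochloride, CNOC.Cl
Why: Weinreb aminolysis with the aluminium amide should open the bridged lactone to the N-methoxy-N-methylamide, freeing the tertiary hydroxyl, and at the same time cleave the acetate; no stereocentre changes.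

Step 6
Reactants: 7 (1R,2R,3R,4S,5R)-4,5-dihydroxy-N-methoxy-N,4-dimethyl-2,3-bis(triethylsilyloxy)cyclohexane-1-carboxamide
Product: 8 (1R,2R,3R,4R,5R)-4-hydroxy-N-methoxy-N,4-dimethyl-5-(methylsulfonyloxy)-2,3-bis(triethylsilyloxy)cyclohexane-1-carboxamide
Conditions: MsCl, Et3N, CH2Cl2, −20 → 0 °C
Reagents that add atoms: methanesulfonyl chloride, CS(=O)(=O)Cl
Why: Sulfonylation through sulfene is selective for the secondary hydroxyl over the tertiary one and leaves the configuration unchanged.

Step 7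
Reactants: 8 (1R,2R,3R,4R,5R)-4-hydroxy-N-methoxy-N,4-dimethyl-5-(methylsulfonyloxy)-2,3-bis(triethylsilyloxy)cyclohexane-1-carboxamide
Product: 9 (1S,2R,3R,4R,6S)-N-methoxy-N,1-dimethyl-2,3-bis(triethylsilyloxy)-7-oxabicyclo[4.1.0]heptane-4-carboxamide
Conditions: K2CO3, MeOH, 0 °C → rt
Reagents that add atoms: none
Why: Intramolecular Williamson (SN2) epoxide closure, in which the tertiary alkoxide and the mesylate are trans-diaxial in the chair with the amide equatorial and backside attack inverts the mesylate carbon, so the epoxide oxygen ends on the face of the former lactone bridge.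

Step 8
Reactants: 9 (1S,2R,3R,4R,6S)-N-methoxy-N,1-dimethyl-2,3-bis(triethylsilyloxy)-7-oxabicyclo[4.1.0]heptane-4-carboxamide
Product: 10 1-[(1S,2R,3R,4R,6S)-1-methyl-2,3-bis(triethylsilyloxy)-7-oxabicyclo[4.1.0]heptan-4-yl]ethan-1-one
Conditions: MeLi, THF, −78 °C; aq. NH4Cl
Reagents that add atoms: methyllithium, [Li]C
Why: Weinreb ketone synthesis, in which the chelated tetrahedral intermediate stops at the ketone stage while the hindered trisubstituted epoxide and the silyl ethers are inert to MeLi at −78 °C.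

Step 9
Reactants: 10 1-[(1S,2R,3R,4R,6S)-1-methyl-2,3-bis(triethylsilyloxy)-7-oxabicyclo[4.1.0]heptan-4-yl]ethan-1-one
Product: 11 1-[(1S,2R,3R,4R,6S)-1-methyl-2,3-bis(triethylsilyloxy)-7-oxabicyclo[4.1.0]heptan-4-yl]ethenyl trifluoromethanesulfonate
Conditions: KN(SiMe3)2, THF, −78 °C; then PhNTf2
Reagents that add atoms: N-phenylbis(trifluoromethanesulfonimide), FC(F)(F)S(=O)(=O)N(c1ccccc1)S(=O)(=O)C(F)(F)F
Why: Kinetic deprotonation of the methyl group (less hindered than the ring α-CH) and O-triflation of the enolate should give the terminal enol triflate, the low temperature avoiding epimerisation at C4 and β-elimination of the silyloxy group.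

Step 10
Reactants: 12 4-methylpent-3-en-1-ol
Product: 13 4-methylpent-3-enal
Conditions: Dess–Martin periodinane, NaHCO3, CH2Cl2, 0 °C; used at once
Reagents that add atoms: none
Why: Dess–Martin oxidation under buffered, non-basic conditions should give the β,γ-unsaturated aldehyde without migration of the double bond.

Step 11
Reactants: 11 1-[(1S,2R,3R,4R,6S)-1-methyl-2,3-bis(triethylsilyloxy)-7-oxabicyclo[4.1.0]heptan-4-yl]ethenyl trifluoromethanesulfonate; 13 4-methylpent-3-enal
Product: 14 (3S)-6-methyl-2-[(1S,2R,3R,4S,6S)-1-methyl-2,3-bis(triethylsilyloxy)-7-oxabicyclo[4.1.0]heptan-4-yl]hepta-1,5-dien-3-ol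
Conditions: CrCl2 (4 equiv), NiCl2 (5 mol%), (R)-N-[2-(4-isopropyl-4,5-dihydro-1,3-oxazol-2-yl)-6-methylphenyl]methanesulfonamide (4.4 equiv), Et3N, LiCl, THF, rt
Reagents that add atoms: none
Why: Nozaki–Hiyama–Kishi coupling, in which NiCl2 catalyses formation of the alkenylchromium species from the triflate and this adds chemoselectively to the aldehyde; the chiral oxazoline–sulfonamide ligand on chromium (the enantiomer that directs addition to the Re face of 13) should set the new carbinol centre as S.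

Step 12
Reactants: 14 (3S)-6-methyl-2-[(1S,2R,3R,4S,6S)-1-methyl-2,3-bis(triethylsilyloxy)-7-oxabicyclo[4.1.0]heptan-4-yl]hepta-1,5-dien-3-ol
Product: 15 (1R,2R,3R,4S,6S)-4-[(3S)-3-hydroxy-6-methylhepta-1,5-dien-2-yl]-1-methyl-7-oxabicyclo[4.1.0]heptane-2,3-diol
Conditions: Bu4NF, AcOH, THF, 0 °C → rt
Reagents that add atoms: none
Why: Buffered fluoride desilylation should remove both triethylsilyl groups without touching the epoxide, which cannot be opened intramolecularly because all three hydroxyls lie on the same ring face as the epoxide oxygen.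

Step 13
Reactants: 15 (1R,2R,3R,4S,6S)-4-[(3S)-3-hydroxy-6-methylhepta-1,5-dien-2-yl]-1-methyl-7-oxabicyclo[4.1.0]heptane-2,3-diol
Product: 16 (1S,2R,3R,4S,6S)-3-hydroxy-1-methyl-4-[(3S)-6-methyl-3-{[(2Z)-2-methylbut-2-enoyl]oxy}hepta-1,5-dien-2-yl]-7-oxabicyclo[4.1.0]heptan-2-yl (2Z)-2-methylbut-2-enoate
Conditions: angelic acid (3 equiv), 2,4,6-Cl3C6H2COCl, Et3N, toluene, rt; then 15, 75 °C
Reagents that add atoms: angelic acid [(2Z)-2-methylbut-2-enoic acid], C/C=C(/C)C(=O)O
Why: Yamaguchi-type acylation with the preformed mixed anhydride and without DMAP (which would isomerise angelate to tiglate) should esterify the unhindered allylic hydroxyl and the equatorial C2 hydroxyl, while the axial C3 hydroxyl, flanked by the equatorial side chain and the new ester, reacts last; no stereocentre changes.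

Step 14
Reactants: 16 (1S,2R,3R,4S,6S)-3-hydroxy-1-methyl-4-[(3S)-6-methyl-3-{[(2Z)-2-methylbut-2-enoyl]oxy}hepta-1,5-dien-2-yl]-7-oxabicyclo[4.1.0]heptan-2-yl (2Z)-2-methylbut-2-enoate
Product: 17 (1S,2R,3R,4S,6S)-3-acetoxy-1-methyl-4-[(3S)-6-methyl-3-{[(2Z)-2-methylbut-2-enoyl]oxy}hepta-1,5-dien-2-yl]-7-oxabicyclo[4.1.0]heptan-2-yl (2Z)-2-methylbut-2-enoate
Conditions: Ac2O, DMAP (cat.), pyridine, CH2Cl2, rt
Reagents that add atoms: acetic anhydride, CC(=O)OC(C)=O
Why: DMAP-catalysed acetylation of the one remaining (axial, secondary) hydroxyl with the small acyl donor; the installed angelates are stable to DMAP once esterified.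

Step 15
Reactants: 17 (1S,2R,3R,4S,6S)-3-acetoxy-1-methyl-4-[(3S)-6-methyl-3-{[(2Z)-2-methylbut-2-enoyl]oxy}hepta-1,5-dien-2-yl]-7-oxabicyclo[4.1.0]heptan-2-yl (2Z)-2-methylbut-2-enoate
Product: 18 (1S,2R,3R,4S,6S)-3-acetoxy-4-[(3S)-4-[(2S)-3,3-dimethyloxiran-2-yl]-3-{[(2Z)-2-methylbut-2-enoyl]oxy}but-1-en-2-yl]-1-methyl-7-oxabicyclo[4.1.0]heptan-2-yl (2Z)-2-methylbut-2-enoate (CNP0118696.1)
Conditions: 1,2:4,5-di-O-isopropylidene-β-L-erythro-2,3-hexodiulo-2,6-pyranose (30 mol%), KHSO5 (as Oxone), K2CO3, Bu4NHSO4, MeCN/(MeO)2CH2/aq. Na2B4O7 buffer, 0 °C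
Reagents that add atoms: potassium peroxymonosulfate, [K+].[O-]S(=O)(=O)OO
Why: Shi asymmetric epoxidation, in which the chiral dioxirane should react with the electron-rich trisubstituted alkene much faster than with the 1,1-disubstituted alkene bearing an allylic ester or with the electron-poor angelates, the L-fructose-derived ketone being the enantiomer expected to deliver oxygen to the face that gives the 2S oxirane (catalyst control).

**Compound list**

1 | 6-methyl-2H-pyran-2-one | CC1=CC=CC(=O)O1 | starting material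
2 | but-3-en-2-one | CC(=O)C=C | starting material
3 | (1R,4R,7R)-7-acetyl-1-methyl-2-oxabicyclo[2.2.2]oct-5-en-3-one | O=C3[C@@H]1C[C@@H](C(C)=O)[C@](C)(O3)C=C1 | intermediate
4 | (1S,4R,5R,6R,7R)-7-acetyl-5,6-dihydroxy-1-methyl-2-oxabicyclo[2.2.2]octan-3-one | O=C3[C@@H]1C[C@@H](C(C)=O)[C@](C)(O3)[C@H](O)[C@@H]1O | intermediate
5 | (1S,4R,5R,6R,7R)-7-acetyl-1-methyl-5,6-bis(triethylsilyloxy)-2-oxabicyclo[2.2.2]octan-3-one | O=C3[C@@H]1C[C@@H](C(C)=O)[C@](C)(O3)[C@H](O[Si](CC)(CC)CC)[C@@H]1O[Si](CC)(CC)CC | intermediate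
6 | (1S,4R,5R,6R,7R)-1-methyl-3-oxo-5,6-bis(triethylsilyloxy)-2-oxabicyclo[2.2.2]octan-7-yl acetate | O=C3[C@@H]1C[C@@H](OC(C)=O)[C@](C)(O3)[C@H](O[Si](CC)(CC)CC)[C@@H]1O[Si](CC)(CC)CC | intermediate
7 | (1R,2R,3R,4S,5R)-4,5-dihydroxy-N-methoxy-N,4-dimethyl-2,3-bis(triethylsilyloxy)cyclohexane-1-carboxamide | CON(C)C(=O)[C@@H]1C[C@@H](O)[C@](C)(O)[C@H](O[Si](CC)(CC)CC)[C@@H]1O[Si](CC)(CC)CC | intermediate
8 | (1R,2R,3R,4R,5R)-4-hydroxy-N-methoxy-N,4-dimethyl-5-(methylsulfonyloxy)-2,3-bis(triethylsilyloxy)cyclohexane-1-carboxamide | CON(C)C(=O)[C@@H]1C[C@@H](OS(C)(=O)=O)[C@](C)(O)[C@H](O[Si](CC)(CC)CC)[C@@H]1O[Si](CC)(CC)CC | intermediate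
9 | (1S,2R,3R,4R,6S)-N-methoxy-N,1-dimethyl-2,3-bis(triethylsilyloxy)-7-oxabicyclo[4.1.0]heptane-4-carboxamide | CON(C)C(=O)[C@@H]1C[C@@H]2O[C@]2(C)[C@H](O[Si](CC)(CC)CC)[C@@H]1O[Si](CC)(CC)CC | intermediate
10 | 1-[(1S,2R,3R,4R,6S)-1-methyl-2,3-bis(triethylsilyloxy)-7-oxabicyclo[4.1.0]heptan-4-yl]ethan-1-one | CC(=O)[C@@H]1C[C@@H]2O[C@]2(C)[C@H](O[Si](CC)(CC)CC)[C@@H]1O[Si](CC)(CC)CC | intermediate
11 | 1-[(1S,2R,3R,4R,6S)-1-methyl-2,3-bis(triethylsilyloxy)-7-oxabicyclo[4.1.0]heptan-4-yl]ethenyl trifluoromethanesulfonate | C=C(OS(=O)(=O)C(F)(F)F)[C@@H]1C[C@@H]2O[C@]2(C)[C@H](O[Si](CC)(CC)CC)[C@@H]1O[Si](CC)(CC)CC | intermediate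
12 | 4-methylpent-3-en-1-ol | CC(C)=CCCO | starting material
13 | 4-methylpent-3-enal | CC(C)=CCC=O | intermediate
14 | (3S)-6-methyl-2-[(1S,2R,3R,4S,6S)-1-methyl-2,3-bis(triethylsilyloxy)-7-oxabicyclo[4.1.0]heptan-4-yl]hepta-1,5-dien-3-ol | C=C([C@H](CC=C(C)C)O)[C@@H]1C[C@@H]2O[C@]2(C)[C@H](O[Si](CC)(CC)CC)[C@@H]1O[Si](CC)(CC)CC | intermediate
15 | (1R,2R,3R,4S,6S)-4-[(3S)-3-hydroxy-6-methylhepta-1,5-dien-2-yl]-1-methyl-7-oxabicyclo[4.1.0]heptane-2,3-diol | C=C([C@H](CC=C(C)C)O)[C@@H]1C[C@@H]2O[C@]2(C)[C@H](O)[C@@H]1O | intermediate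
16 | (1S,2R,3R,4S,6S)-3-hydroxy-1-methyl-4-[(3S)-6-methyl-3-{[(2Z)-2-methylbut-2-enoyl]oxy}hepta-1,5-dien-2-yl]-7-oxabicyclo[4.1.0]heptan-2-yl (2Z)-2-methylbut-2-enoate | C=C([C@H](CC=C(C)C)OC(=O)/C(C)=C\C)[C@@H]1C[C@@H]2O[C@]2(C)[C@H](OC(=O)/C(C)=C\C)[C@@H]1O | intermediate
17 | (1S,2R,3R,4S,6S)-3-acetoxy-1-methyl-4-[(3S)-6-methyl-3-{[(2Z)-2-methylbut-2-enoyl]oxy}hepta-1,5-dien-2-yl]-7-oxabicyclo[4.1.0]heptan-2-yl (2Z)-2-methylbut-2-enoate | C=C([C@H](CC=C(C)C)OC(=O)/C(C)=C\C)[C@@H]1C[C@@H]2O[C@]2(C)[C@H](OC(=O)/C(C)=C\C)[C@@H]1OC(C)=O | intermediate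
18 | (1S,2R,3R,4S,6S)-3-acetoxy-4-[(3S)-4-[(2S)-3,3-dimethyloxiran-2-yl]-3-{[(2Z)-2-methylbut-2-enoyl]oxy}but-1-en-2-yl]-1-methyl-7-oxabicyclo[4.1.0]heptan-2-yl (2Z)-2-methylbut-2-enoate | C=C([C@H](C[C@@H]1OC1(C)C)OC(=O)/C(C)=C\C)[C@@H]1C[C@@H]2O[C@]2(C)[C@H](OC(=O)/C(C)=C\C)[C@@H]1OC(C)=O | target

**Step count and risks**

Total steps: 15. Longest linear sequence: 14 (steps 1–9 and 11–15; step 10 makes the aldehyde partner).

Steps most likely to fail:

1. Step 1 (the proposed new method). What may go wrong: binding of the pyranone carbonyl to boron slows turnover, and warming to force conversion erodes endo and facial selectivity. Fallback with known chemistry, setting out from 1 and 2 and coming back at 4: 1 and 2 are heated without catalyst (toluene, 85 °C, sealed tube, BHT), the established thermal pyranone cycloaddition, to give after chromatographic removal of the exo isomer the racemic endo adduct F1. OsO4/NMO as in step 2 gives the racemic diol F2. Lipase from Burkholderia cepacia with vinyl acetate in tert-butyl methyl ether acetylates the less hindered 5-hydroxyl of the unwanted enantiomer to give the monoacetate of ent-4 F3, and unreacted 4 is separated by chromatography and enters step 3.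

2. Step 11. What may go wrong: poor facial selectivity in the addition of the alkenylchromium species (ligand control overridden by the neighbouring ring stereocentres), and double-bond migration in the β,γ-unsaturated aldehyde. Fallback, setting out from 11 and 13 and coming back at 14: coupling with CrCl2/NiCl2 in DMF without the chiral ligand gives 14 mixed with its (3R)-epimer F4. Dess–Martin oxidation of the mixture gives the enone F5. Corey–Bakshi–Shibata reduction with catecholborane and (R)-1-methyl-3,3-diphenyltetrahydro-1H,3H-pyrrolo[1,2-c][1,3,2]oxazaborole (toluene, −78 °C), in which the alkenyl group is the large substituent, should return 14 alone.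

3. Step 13. What may go wrong: insufficient site discrimination between the two ring hydroxyls, or over-acylation to the tris-ester. Fallback, setting out from 14 and coming back at 16: 14 is angeloylated at its only free hydroxyl with the same mixed anhydride to give the mono-angelate F6. Bu4NF/AcOH gives the diol F7. Bu2SnO (toluene, reflux, removal of water) gives the dibutylstannylene acetal F8, in which the equatorial oxygen on C2 is the activated one, and the mixed anhydride at room temperature acylates that oxygen to give 16.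

**Further compounds**

F1 | step 1 | racemate of 3 (3 and its enantiomer) | O=C3[C@@H]1C[C@@H](C(C)=O)[C@](C)(O3)C=C1.O=C3[C@H]1C[C@H](C(C)=O)[C@@](C)(O3)C=C1
F2 | step 1 | racemate of 4 (4 and its enantiomer) | O=C3[C@@H]1C[C@@H](C(C)=O)[C@](C)(O3)[C@H](O)[C@@H]1O.O=C3[C@H]1C[C@H](C(C)=O)[C@@](C)(O3)[C@@H](O)[C@H]1O
F3 | step 1 | (1R,4S,5S,6S,7S)-7-acetyl-6-hydroxy-1-methyl-3-oxo-2-oxabicyclo[2.2.2]octan-5-yl acetate (5-O-acetate of ent-4) | O=C3[C@H]1C[C@H](C(C)=O)[C@@](C)(O3)[C@@H](O)[C@H]1OC(C)=O
F4 | step 11 | (3R)-6-methyl-2-[(1S,2R,3R,4S,6S)-1-methyl-2,3-bis(triethylsilyloxy)-7-oxabicyclo[4.1.0]heptan-4-yl]hepta-1,5-dien-3-ol (carbinol epimer of 14) | C=C([C@@H](CC=C(C)C)O)[C@@H]1C[C@@H]2O[C@]2(C)[C@H](O[Si](CC)(CC)CC)[C@@H]1O[Si](CC)(CC)CC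
F5 | step 11 | 6-methyl-2-[(1S,2R,3R,4S,6S)-1-methyl-2,3-bis(triethylsilyloxy)-7-oxabicyclo[4.1.0]heptan-4-yl]hepta-1,5-dien-3-one | C=C(C(=O)CC=C(C)C)[C@@H]1C[C@@H]2O[C@]2(C)[C@H](O[Si](CC)(CC)CC)[C@@H]1O[Si](CC)(CC)CC
F6 | step 13 | (3S)-6-methyl-2-[(1S,2R,3R,4S,6S)-1-methyl-2,3-bis(triethylsilyloxy)-7-oxabicyclo[4.1.0]heptan-4-yl]hepta-1,5-dien-3-yl (2Z)-2-methylbut-2-enoate | C=C([C@H](CC=C(C)C)OC(=O)/C(C)=C\C)[C@@H]1C[C@@H]2O[C@]2(C)[C@H](O[Si](CC)(CC)CC)[C@@H]1O[Si](CC)(CC)CC
F7 | step 13 | (3S)-2-[(1R,2R,3R,4S,6S)-2,3-dihydroxy-1-methyl-7-oxabicyclo[4.1.0]heptan-4-yl]-6-methylhepta-1,5-dien-3-yl (2Z)-2-methylbut-2-enoate | C=C([C@H](CC=C(C)C)OC(=O)/C(C)=C\C)[C@@H]1C[C@@H]2O[C@]2(C)[C@H](O)[C@@H]1O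
F8 | step 13 | 2,3-O-dibutylstannylene acetal of F7 | C=C([C@H](CC=C(C)C)OC(=O)/C(C)=C\C)[C@@H]1C[C@@H]2O[C@]2(C)[C@@H]3O[Sn](CCCC)(CCCC)O[C@H]13
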